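**Remark:** The SMILES string is read as (2′S,12′S). The chain is numbered C1′ (benzylic) to C13′, the ring C1 (carboxyl-bearing) to C6 (chain-bearing), and the carboxyl carbon is C7.

## Analysis of the target

The target is a β-resorcylic acid: one benzene ring (C1–C6) with the carboxyl carbon C7 on C1, free hydroxyls on C2 and C4, and a saturated, unbranched thirteen-carbon chain (C1′–C13′) on C6. The only stereocentres are C2′ and C12′, both S and both acetoxylated. They lie ten bonds apart, so neither can steer the other and each needs its own source of chirality. C2′ sits between two methylene groups of similar size, the benzylic C1′ and the chain carbon C3′, so reduction of a C2′ ketone would rest on a weak steric bias. The sensitive functions are the two secondary acetates, the salicylic-type acid (which loses CO2 on heating), and the 1,5-relation between the C2′ oxygen and C7: a free C2′ hydroxyl closes onto C7 to give a 3,4-dihydroisocoumarin. The difficulty therefore lies less in the skeleton than in delivering two remote, independently controlled C–O centres directly as acetates, without ever freeing the C2′ oxygen, and in a final deprotection that leaves the esters alone. The strategy rests on one feature: a secondary acetate R2CH–OAc is the Baeyer–Villiger product of the methyl ketone R2CH–COCH3. C2′ and C12′ can thus be built as carbon-substituted centres by auxiliary-controlled enolate alkylation, where C1′ and C3′ enter in different roles (electrophile and enolate backbone), and then converted into both acetates in one stereoretentive oxidation.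

## Retrosynthetic reasoning

**28 to 27.** The three O–benzyl bonds (ester on C7, ethers on O2 and O4) are cut. The forward reaction is a neutral hydrogenolysis, the one deprotection that leaves two aliphatic acetates and a decarboxylation-prone acid untouched. Benzyl groups also withstand the bases, organometallics and peracid used earlier.

**27 to 25.** The C2′–O and C12′–O bonds are cut together, each acetoxy oxygen being replaced by a direct bond from the stereocentre to the acetyl carbon. Cutting here and not at the acyl C–O bonds means the C2′ oxygen never exists as a free hydroxyl next to C7. It also turns both stereocentres into carbonyl alpha-carbons that enolate chemistry can set. The forward reaction must insert oxygen with migration of the secondary carbon and with retention.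

**25 to 23.** Each acetyl group is cut at its CO–CH3 bond, which leads to diacid 23. The acid oxidation level is what auxiliary alkylation delivers. The forward step needs a methyl donor that stops at the ketone, because 25 has epimerisable centres beside both carbonyls.

**23 to 21.** The two carboxyl groups are traced to N-acyl oxazolidinones. The forward cleavage has to act at both exocyclic imide carbonyls and spare the hindered benzyl ester on C7.

**21 to 19 and 8.** The C1′–C2′ bond is cut. This is the natural seam between ring and chain: the benzylic carbon becomes an SN2 electrophile (8) and C2′ the alpha-carbon of an imide enolate (from 19). C1′ and C3′ are then told apart by their roles and not by their size, under the control of auxiliary 17. A cut at C2′–C3′ would need an unactivated alkyl halide and an enolate sitting next to the C7 ester.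

**19 to 16 and 17, and 16 to 15.** The N-acyl bond to 17 is cut and acid 16 is traced to its tert-butyl ester 15. The ester keeps the two ends of the C13 backbone apart until the first centre is in place.

**15 to 13.** The C12′–C13′ bond is cut: C13′ enters as a methyl electrophile on the enolate of 13 under the control of auxiliary 11. Methylating a long-chain imide is preferred to alkylating a propionyl imide with a long-chain halide, because oxazolidinone enolates react well only with small or activated electrophiles. The two termini need opposite senses of induction (at C2′ the incoming group ranks second, at C12′ third), so the enantiomeric auxiliaries 11 and 17 are used.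

**13 to 10 and 11, and 10 to 9.** The N-acyl bond is cut, and monoester 10 is traced to the symmetric diacid 9.

**8 to 7, 5, 4 and 1.** The iodide comes from the chloride, the ester from the acid, and the acid from the aldehyde. The C1–C7 bond is cut last: a formylation of the 3,5-dioxygenated benzyl alcohol 1 installs C7 and the benzylic chloride in one operation. This path is preferred to radical halogenation of the methyl group of a fully benzylated 6-methylresorcylate, where the electron-rich ring and the benzylic ether positions compete for the halogen.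

## Alternatives that were turned down

**Alternative 1:** Biomimetic ring synthesis.
- Disconnection: the ring is opened at C1–C6, back to an open-chain tetracarbonyl compound masked as diketo-dioxinone A1.
- Forward key step: heating A1 with the ester-forming alcohol opens the dioxinone by a retro-[4+2] reaction to an acylketene, which is trapped as triketo ester A2. Mild base then closes C1–C6 by intramolecular aldol addition, and dehydration and enolisation give resorcylate A3.
- For: the ring is made late with both phenols free and no regiochemical question, and no electron-rich arene has to survive an oxidant. On these points it is stronger than the chosen route.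
- Against: A1 must already carry both oxygen stereocentres as silyl ethers, so two separate asymmetric C–O constructions are needed before the key step. The C2′ silyloxy group of A2 is beta to the C6 ketone and can eliminate under the basic closure. After aromatisation two silyl ethers must be exchanged for acetates beside two free phenols, and the freed C2′ hydroxyl stands 1,5 to C7 and lactonises.
- Comparison: the chosen route spends more steps on the arene fragment. In return it forms the acetates directly and draws both centres from one uniform, predictable operation.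

**Alternative 2:** Aryne insertion.
- Disconnection: C6–C1′ and C1–C7 are cut together, back to an aryne and a malonate.
- Forward key step: fluoride releases the aryne from silyl triflate A4. The carbanion of malonate A5 adds at the aryne carbon remote from the flanking benzyloxy group, the aryl anion attacks an ester carbonyl, and the four-membered intermediate opens. The net result is insertion into a C–C(=O) bond to give homophthalate A6, with no lasting ring closure.
- For: the whole substitution pattern of the ring, with C7 and C1′, arrives in one step, with regiochemistry set by the alkoxy group. This is shorter than the four steps to 8.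
- Against: A6 holds only C1′ and C2′ of the chain, C2′ as an ester carbon, and no stereocentre. That ester must be told apart from the C7 benzyl ester, reduced, and joined to an eleven-carbon unit. C2′ then has to be set at a carbonyl flanked by two similar methylene groups, giving a free hydroxyl next to C7, and C12′ needs a separate operation. A4 itself takes several steps.
- Comparison: stronger for the arene core, but it leaves the stereochemical and acetate problem open, which is exactly what the chosen strategy solves.

**Alternative 3:** Ynoate cycloaddition.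
- Disconnection: C1–C2 and C5–C6 of the ring are cut, back to ynoate A7 (which carries the whole chain with both acetates) and cyclic diene A8.
- Forward key step: a thermal [4+2] reaction joins the silyloxy-bearing diene terminus to the alpha-carbon of A7. The bicyclic adduct loses its saturated gem-dimethyl bridge as an alkene by a retro-[4+2] reaction, and desilylation gives A9.
- For: ring, free phenols and both acetates arrive in one step, and only one benzyl ester remains to be removed. In convergence and protecting-group economy it is as strong as or stronger than the chosen route.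
- Against: the stereochemical burden moves entirely into A7, whose two acetoxy centres need two separate asymmetric steps. A β-alkyl ynoate with a trisubstituted diene needs prolonged heating. Under such conditions the homopropargylic acetate of A7 can eliminate, and the fresh phenols beside acetates invite acyl transfer.
- Comparison: the chosen route is longer in the arene part. It runs at or below room temperature once the acetates exist, and takes both centres from the same auxiliary chemistry followed by a stereospecific rearrangement.

Key step: step 13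

## Route

Step 1
Reactants: 1 3,5-bis(benzyloxy)benzyl alcohol
Product: 4 2,4-bis(benzyloxy)-6-(chloromethyl)benzaldehyde, via 3,5-bis(benzyloxy)benzyl chloride 2 (not isolated), via aryliminium chloride 3 (not isolated)
Conditions: POCl3 (3 equiv), DMF, 0 °C → 75 °C; then aq. NaOAc, rt
Reagents that add atoms: N,N-dimethylformamide CN(C)C=O (formyl carbon); phosphoryl chloride O=P(Cl)(Cl)Cl (chlorine); water O (aldehyde oxygen)
Why: Vilsmeier–Haack reaction: the chloroiminium salt first turns the benzylic alcohol into chloride 2 and then formylates the ring carbon that is para to one benzyloxy group and ortho to the other, the site between the two ethers being more crowded; aqueous acetate hydrolyses iminium salt 3. The same one-pot chlorination–formylation is known for the corresponding dimethyl ether.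

Step 2
Reactants: 4 2,4-bis(benzyloxy)-6-(chloromethyl)benzaldehyde
Product: 5 2,4-bis(benzyloxy)-6-(chloromethyl)benzoic acid
Conditions: NaClO2, NaH2PO4, 2-methyl-2-butene, t-BuOH/THF/H2O, 0 °C → rt
Reagents that add atoms: sodium chlorite [Na+].[O-]Cl=O
Why: Pinnick (Lindgren) oxidation: chlorous acid adds to the hindered aldehyde and fragments to the acid, while 2-methyl-2-butene removes hypochlorous acid before it can chlorinate the electron-rich ring; the weakly acidic buffer leaves the CH2Cl group and the benzyl ethers alone.

Step 3
Reactants: 5 2,4-bis(benzyloxy)-6-(chloromethyl)benzoic acid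
Product: 7 benzyl 2,4-bis(benzyloxy)-6-(chloromethyl)benzoate, via acid chloride 6 (not isolated)
Conditions: (COCl)2, cat. DMF, CH2Cl2, 0 °C → rt, evaporate; then BnOH, i-Pr2NEt, cat. DMAP, CH2Cl2, 0 °C → rt
Reagents that add atoms: benzyl alcohol OCc1ccccc1
Why: Base-free acid chloride formation followed by DMAP-catalysed acylation of benzyl alcohol; no carboxylate is ever present beside the CH2Cl group, so closure to the five-membered lactone is avoided, and the hindered amine does not quaternise at the benzylic chloride.

Step 4
Reactants: 7 benzyl 2,4-bis(benzyloxy)-6-(chloromethyl)benzoate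
Product: 8 benzyl 2,4-bis(benzyloxy)-6-(iodomethyl)benzoate
Conditions: NaI (3 equiv), acetone, rt, dark; used promptly
Reagents that add atoms: sodium iodide [Na+].[I-]
Why: Finkelstein exchange, an SN2 displacement driven by precipitation of NaCl, gives the more reactive benzylic iodide for the enolate alkylation; both benzyloxy groups are meta to the CH2I carbon, so the halide is not prone to ionisation.

Step 5
Reactants: 9 tridecanedioic acid
Product: 10 13-(tert-butoxy)-13-oxotridecanoic acid
Conditions: Me2NCH(Ot-Bu)2 (1.1 equiv), toluene, 85 °C; separation from diacid and diester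
Reagents that add atoms: N,N-dimethylformamide di-tert-butyl acetal CN(C)C(OC(C)(C)C)OC(C)(C)C
Why: Monoesterification by tert-butyl transfer from the protonated formamide acetal to the carboxylate; with about one equivalent the outcome is statistical, and the monoester is separated from recovered diacid and neutral diester by extraction and chromatography.

Step 6
Reactants: 10 13-(tert-butoxy)-13-oxotridecanoic acid; 11 (4S)-4-benzyl-1,3-oxazolidin-2-one
Product: 13 tert-butyl 13-[(4S)-4-benzyl-2-oxo-1,3-oxazolidin-3-yl]-13-oxotridecanoate, via mixed pivalic anhydride 12 (not isolated)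
Conditions: t-BuCOCl, Et3N, THF, −20 °C; then LiCl, 11, −20 °C → rt
Reagents that add atoms: none
Why: N-acylation of the oxazolidinone through the mixed pivalic anhydride with LiCl/Et3N activation, which needs no strong base; attack occurs at the unhindered carbonyl of the anhydride and the tert-butyl ester is inert.

Step 7
Reactants: 13 tert-butyl 13-[(4S)-4-benzyl-2-oxo-1,3-oxazolidin-3-yl]-13-oxotridecanoate
Product: 15 tert-butyl (12S)-13-[(4S)-4-benzyl-2-oxo-1,3-oxazolidin-3-yl]-12-methyl-13-oxotridecanoate, via sodium Z-enolate 14 (not isolated)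
Conditions: NaN(SiMe3)2 (1.1 equiv), THF, −78 °C; MeI (5 equiv), −78 → −40 °C
Reagents that add atoms: iodomethane CI
Why: Evans alkylation: the chelated Z-enolate 14 is methylated on the face opposite the C4 benzyl group of the (S)-auxiliary, which sets C12′ as S (acyl > chain > methyl). The remote tert-butyl ester is far less acidic and is not enolised, and the minor diastereomer should be removable by chromatography.

Step 8
Reactants: 15 tert-butyl (12S)-13-[(4S)-4-benzyl-2-oxo-1,3-oxazolidin-3-yl]-12-methyl-13-oxotridecanoate
Product: 16 (12S)-13-[(4S)-4-benzyl-2-oxo-1,3-oxazolidin-3-yl]-12-methyl-13-oxotridecanoic acid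
Conditions: CF3CO2H/CH2Cl2 (1:3), 0 °C → rt
Reagents that add atoms: none
Why: Acidolysis of the tert-butyl ester through the tert-butyl cation with loss of isobutene; the imide and its alpha stereocentre are stable to anhydrous acid.

Step 9
Reactants: 16 (12S)-13-[(4S)-4-benzyl-2-oxo-1,3-oxazolidin-3-yl]-12-methyl-13-oxotridecanoic acid; 17 (4R)-4-benzyl-1,3-oxazolidin-2-one
Product: 19 (4R)-4-benzyl-3-{(12S)-13-[(4S)-4-benzyl-2-oxo-1,3-oxazolidin-3-yl]-12-methyl-13-oxotridecanoyl}-1,3-oxazolidin-2-one, via mixed pivalic anhydride 18 (not isolated)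
Conditions: t-BuCOCl, Et3N, THF, −20 °C; then LiCl, 17, −20 °C → rt
Reagents that add atoms: none
Why: The same mixed-anhydride N-acylation, now with the enantiomeric auxiliary; the alpha-methyl imide terminus does not epimerise under Et3N/LiCl because enolisation of an alpha-branched imide is disfavoured by A(1,3) strain.

Step 10
Reactants: 19 (4R)-4-benzyl-3-{(12S)-13-[(4S)-4-benzyl-2-oxo-1,3-oxazolidin-3-yl]-12-methyl-13-oxotridecanoyl}-1,3-oxazolidin-2-one; 8 benzyl 2,4-bis(benzyloxy)-6-(iodomethyl)benzoate
Product: 21 benzyl 2,4-bis(benzyloxy)-6-{(2S,12S)-2-[(4R)-4-benzyl-2-oxo-1,3-oxazolidine-3-carbonyl]-13-[(4S)-4-benzyl-2-oxo-1,3-oxazolidin-3-yl]-12-methyl-13-oxotridecyl}benzoate, via sodium Z-enolate 20 (not isolated)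
Conditions: NaN(SiMe3)2 (1.0 equiv), THF, −78 °C; 8 (1.1 equiv) in THF, −78 → −30 °C
Reagents that add atoms: none
Why: Evans alkylation: one equivalent of base deprotonates only the unbranched imide terminus, since the alpha-methyl terminus would meet A(1,3) strain on enolisation. The chelated Z-enolate 20 is attacked by the benzylic iodide on the face opposite the benzyl group of the (R)-auxiliary, which sets C2′ as S (acyl > CH2Ar > chain). The hindered ester and the ethers of 8 do not interfere with SN2 at the CH2I carbon.

Step 11
Reactants: 21 benzyl 2,4-bis(benzyloxy)-6-{(2S,12S)-2-[(4R)-4-benzyl-2-oxo-1,3-oxazolidine-3-carbonyl]-13-[(4S)-4-benzyl-2-oxo-1,3-oxazolidin-3-yl]-12-methyl-13-oxotridecyl}benzoate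
Product: 23 (2S,12S)-2-{3,5-bis(benzyloxy)-2-[(benzyloxy)carbonyl]benzyl}-12-methyltridecanedioic acid, via diperoxy acid 22 (not isolated)
Conditions: LiOH, 30% H2O2, THF/H2O (3:1), 0 °C; aq. Na2SO3; 1 M HCl
Reagents that add atoms: hydrogen peroxide OO
Why: Hydroperoxide cleavage of N-acyloxazolidinones: the small alpha-effect nucleophile LiOOH attacks the exocyclic carbonyl even of branched imides, giving percarboxylate 22 and releasing both auxiliaries, and sulfite reduces the peracid functions. The 2,6-disubstituted benzyl benzoate is too hindered to be cleaved at 0 °C, and neither alpha centre is enolised.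

Step 12
Reactants: 23 (2S,12S)-2-{3,5-bis(benzyloxy)-2-[(benzyloxy)carbonyl]benzyl}-12-methyltridecanedioic acid
Product: 25 benzyl 6-[(2S,12S)-2-acetyl-12-methyl-13-oxotetradecyl]-2,4-bis(benzyloxy)benzoate, via diacyl dichloride 24 (not isolated)
Conditions: (COCl)2, cat. DMF, CH2Cl2, 0 °C → rt, evaporate; then Me2CuLi (from MeLi and CuI, 6 equiv), Et2O/THF, −78 °C; aq. NH4Cl
Reagents that add atoms: methyllithium [Li]C (delivered as Me2CuLi)
Why: Ketone synthesis from acid chlorides and a Gilman cuprate: the acyl chlorides are formed without base, and the monovalent copper reagent transfers one methyl group per acyl chloride at −78 °C without adding to the ketones formed or to the hindered benzyl ester. The weakly basic cuprate leaves both alpha stereocentres untouched.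

Step 13
Reactants: 25 benzyl 6-[(2S,12S)-2-acetyl-12-methyl-13-oxotetradecyl]-2,4-bis(benzyloxy)benzoate
Product: 27 benzyl 2,4-bis(benzyloxy)-6-[(2S,12S)-2,12-diacetoxytridecyl]benzoate, via Criegee bis-adduct 26 (not isolated)
Conditions: mCPBA (5 equiv), Na2HPO4 (10 equiv), CH2Cl2, rt, dark
Reagents that add atoms: 3-chloroperoxybenzoic acid OOC(=O)c1cccc(Cl)c1
Why: Baeyer–Villiger oxidation of alpha-branched methyl ketones, a known route to secondary acetates. The peracid adds to each carbonyl to give the peroxy hemiketals 26, and the group antiperiplanar to the O–O bond then shifts from carbon to oxygen as 3-chlorobenzoate leaves. The secondary carbons C2′ and C12′ migrate in preference to methyl because they carry the partial positive charge of the transition state better, so the C2′–O and C12′–O bonds form and only acetates result. The shift is a suprafacial 1,2-migration in which the migrating carbon keeps its bonding face, so both centres are transferred with retention: the S configuration fixed at C2′ by the (R)-auxiliary in step 10 and at C12′ by the (S)-auxiliary in step 7 becomes the S configuration of the acetoxy carbons, the priority order being unchanged when oxygen replaces the acyl carbon. No ring is closed and no new stereocentre is created. The selectivity needed is for the ketones over the arene and the benzylic ether positions: the ring is deactivated by the C1 ester, both activated ring positions are flanked by substituents, and the molecule has no alkene, amine or sulfide. Solid Na2HPO4 takes up 3-chlorobenzoic acid, which suppresses acid-catalysed enolisation of the ketones before migration and acid-promoted damage to the acetates afterwards.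

Step 14
Reactants: 27 benzyl 2,4-bis(benzyloxy)-6-[(2S,12S)-2,12-diacetoxytridecyl]benzoate
Product: 28 2-[(2S,12S)-2,12-diacetoxytridecyl]-4,6-dihydroxybenzoic acid
Conditions: H2 (1 atm), 10% Pd/C, EtOAc, rt
Reagents that add atoms: none
Why: Hydrogenolysis of the benzyl ester and both aryl benzyl ethers on zerovalent palladium under neutral conditions; the aliphatic acetates, the ring and both stereocentres are unaffected, and the acid is released without base or heat, so neither decarboxylation nor acyl transfer is expected.

## Compound list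

1 | 3,5-bis(benzyloxy)benzyl alcohol | OCc1cc(OCc2ccccc2)cc(OCc2ccccc2)c1 | starting material
2 | 3,5-bis(benzyloxy)benzyl chloride | ClCc1cc(OCc2ccccc2)cc(OCc2ccccc2)c1 | intermediate
3 | N-{[2,4-bis(benzyloxy)-6-(chloromethyl)phenyl]methylidene}-N-methylmethanaminium chloride | C[N+](C)=Cc1c(CCl)cc(OCc2ccccc2)cc1OCc1ccccc1.[Cl-] | intermediate
4 | 2,4-bis(benzyloxy)-6-(chloromethyl)benzaldehyde | ClCc1cc(OCc2ccccc2)cc(OCc2ccccc2)c1C=O | intermediate
5 | 2,4-bis(benzyloxy)-6-(chloromethyl)benzoic acid | ClCc1cc(OCc2ccccc2)cc(OCc2ccccc2)c1C(=O)O | intermediate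
6 | 2,4-bis(benzyloxy)-6-(chloromethyl)benzoyl chloride | ClCc1cc(OCc2ccccc2)cc(OCc2ccccc2)c1C(Cl)=O | intermediate
7 | benzyl 2,4-bis(benzyloxy)-6-(chloromethyl)benzoate | ClCc1cc(OCc2ccccc2)cc(OCc2ccccc2)c1C(=O)OCc1ccccc1 | intermediate
8 | benzyl 2,4-bis(benzyloxy)-6-(iodomethyl)benzoate | ICc1cc(OCc2ccccc2)cc(OCc2ccccc2)c1C(=O)OCc1ccccc1 | intermediate
9 | tridecanedioic acid | OC(=O)CCCCCCCCCCCC(=O)O | starting material
10 | 13-(tert-butoxy)-13-oxotridecanoic acid | CC(C)(C)OC(=O)CCCCCCCCCCCC(=O)O | intermediate
11 | (4S)-4-benzyl-1,3-oxazolidin-2-one | O=C1N[C@@H](Cc2ccccc2)CO1 | starting material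
12 | 13-(tert-butoxy)-13-oxotridecanoic 2,2-dimethylpropanoic anhydride | CC(C)(C)OC(=O)CCCCCCCCCCCC(=O)OC(=O)C(C)(C)C | intermediate
13 | tert-butyl 13-[(4S)-4-benzyl-2-oxo-1,3-oxazolidin-3-yl]-13-oxotridecanoate | CC(C)(C)OC(=O)CCCCCCCCCCCC(=O)N1[C@@H](Cc2ccccc2)COC1=O | intermediate
14 | sodium (1Z)-1-[(4S)-4-benzyl-2-oxo-1,3-oxazolidin-3-yl]-13-(tert-butoxy)-13-oxotridec-1-en-1-olate | [Na+].[O-]/C(=C\CCCCCCCCCCC(=O)OC(C)(C)C)N1[C@@H](Cc2ccccc2)COC1=O | intermediate
15 | tert-butyl (12S)-13-[(4S)-4-benzyl-2-oxo-1,3-oxazolidin-3-yl]-12-methyl-13-oxotridecanoate | CC(C)(C)OC(=O)CCCCCCCCCC[C@H](C)C(=O)N1[C@@H](Cc2ccccc2)COC1=O | intermediate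
16 | (12S)-13-[(4S)-4-benzyl-2-oxo-1,3-oxazolidin-3-yl]-12-methyl-13-oxotridecanoic acid | OC(=O)CCCCCCCCCC[C@H](C)C(=O)N1[C@@H](Cc2ccccc2)COC1=O | intermediate
17 | (4R)-4-benzyl-1,3-oxazolidin-2-one | O=C1N[C@H](Cc2ccccc2)CO1 | starting material
18 | (12S)-13-[(4S)-4-benzyl-2-oxo-1,3-oxazolidin-3-yl]-12-methyl-13-oxotridecanoic 2,2-dimethylpropanoic anhydride | CC(C)(C)C(=O)OC(=O)CCCCCCCCCC[C@H](C)C(=O)N1[C@@H](Cc2ccccc2)COC1=O | intermediate
19 | (4R)-4-benzyl-3-{(12S)-13-[(4S)-4-benzyl-2-oxo-1,3-oxazolidin-3-yl]-12-methyl-13-oxotridecanoyl}-1,3-oxazolidin-2-one | O=C(CCCCCCCCCC[C@H](C)C(=O)N1[C@@H](Cc2ccccc2)COC1=O)N1[C@H](Cc2ccccc2)COC1=O | intermediate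
20 | sodium (1Z,12S)-1-[(4R)-4-benzyl-2-oxo-1,3-oxazolidin-3-yl]-13-[(4S)-4-benzyl-2-oxo-1,3-oxazolidin-3-yl]-12-methyl-13-oxotridec-1-en-1-olate | [Na+].[O-]/C(=C\CCCCCCCCC[C@H](C)C(=O)N1[C@@H](Cc2ccccc2)COC1=O)N1[C@H](Cc2ccccc2)COC1=O | intermediate
21 | benzyl 2,4-bis(benzyloxy)-6-{(2S,12S)-2-[(4R)-4-benzyl-2-oxo-1,3-oxazolidine-3-carbonyl]-13-[(4S)-4-benzyl-2-oxo-1,3-oxazolidin-3-yl]-12-methyl-13-oxotridecyl}benzoate | O=C([C@@H](CCCCCCCCC[C@H](C)C(=O)N1[C@@H](Cc2ccccc2)COC1=O)Cc1cc(OCc2ccccc2)cc(OCc2ccccc2)c1C(=O)OCc1ccccc1)N1[C@H](Cc2ccccc2)COC1=O | intermediate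
22 | (2S,12S)-2-{3,5-bis(benzyloxy)-2-[(benzyloxy)carbonyl]benzyl}-12-methyltridecanediperoxoic acid (present as its dilithium salt) | OOC(=O)[C@@H](CCCCCCCCC[C@H](C)C(=O)OO)Cc1cc(OCc2ccccc2)cc(OCc2ccccc2)c1C(=O)OCc1ccccc1 | intermediate
23 | (2S,12S)-2-{3,5-bis(benzyloxy)-2-[(benzyloxy)carbonyl]benzyl}-12-methyltridecanedioic acid | OC(=O)[C@@H](CCCCCCCCC[C@H](C)C(=O)O)Cc1cc(OCc2ccccc2)cc(OCc2ccccc2)c1C(=O)OCc1ccccc1 | intermediate
24 | (2S,12S)-2-{3,5-bis(benzyloxy)-2-[(benzyloxy)carbonyl]benzyl}-12-methyltridecanedioyl dichloride | ClC(=O)[C@@H](CCCCCCCCC[C@H](C)C(Cl)=O)Cc1cc(OCc2ccccc2)cc(OCc2ccccc2)c1C(=O)OCc1ccccc1 | intermediate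
25 | benzyl 6-[(2S,12S)-2-acetyl-12-methyl-13-oxotetradecyl]-2,4-bis(benzyloxy)benzoate | CC(=O)[C@@H](CCCCCCCCC[C@H](C)C(C)=O)Cc1cc(OCc2ccccc2)cc(OCc2ccccc2)c1C(=O)OCc1ccccc1 | intermediate
26 | benzyl 2,4-bis(benzyloxy)-6-{(2S,12S)-2-[1-(3-chlorobenzoylperoxy)-1-hydroxyethyl]-13-(3-chlorobenzoylperoxy)-13-hydroxy-12-methyltetradecyl}benzoate (mixture at the two hemiketal carbons) | CC(O)(OOC(=O)c1cccc(Cl)c1)[C@@H](CCCCCCCCC[C@H](C)C(C)(O)OOC(=O)c1cccc(Cl)c1)Cc1cc(OCc2ccccc2)cc(OCc2ccccc2)c1C(=O)OCc1ccccc1 | intermediate
27 | benzyl 2,4-bis(benzyloxy)-6-[(2S,12S)-2,12-diacetoxytridecyl]benzoate | CC(=O)O[C@@H](CCCCCCCCC[C@H](C)OC(C)=O)Cc1cc(OCc2ccccc2)cc(OCc2ccccc2)c1C(=O)OCc1ccccc1 | intermediate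
28 | 2-[(2S,12S)-2,12-diacetoxytridecyl]-4,6-dihydroxybenzoic acid | CC(=O)O[C@@H](CCCCCCCCC[C@H](C)OC(C)=O)Cc1cc(O)cc(O)c1C(=O)O | target

## Step count and least certain steps

Total step count: 14. Longest linear sequence: 10 steps (steps 5 to 14, from 9). The aryl branch (steps 1 to 4) joins at step 10.

**Step 13 (key step).** The oxygen insertion may stall at the more hindered C2′ ketone, since peracid oxidation of acyclic methyl ketones is slow. Forcing it with more peracid, heat or time invites oxidation of the dialkoxy ring or of the benzylic ether positions. The fallback sets out from 25 and returns at 28. It reverses the order of deprotection and oxidation, so that the ring passes through the oxidation as its deactivated diacetate.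
- Hydrogenolysis of 25 (H2, Pd/C, EtOAc) gives 2-[(2S,12S)-2-acetyl-12-methyl-13-oxotetradecyl]-4,6-dihydroxybenzoic acid F1.
- Acetic anhydride in pyridine, with aqueous work-up, gives 2,4-diacetoxy-6-[(2S,12S)-2-acetyl-12-methyl-13-oxotetradecyl]benzoic acid F2.
- The acylated ring now tolerates the stronger trifluoroperacetic acid (buffered with Na2HPO4, CH2Cl2, 0 °C), which should give 2,4-diacetoxy-6-[(2S,12S)-2,12-diacetoxytridecyl]benzoic acid F3.
- The two aryl acetates, far more electrophilic than the alkyl acetates, are removed with ammonium acetate in aqueous methanol to give 28.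

**Step 10.** The alkylation may stay incomplete, because the sodium enolate fragments on warming before the ortho-substituted benzylic iodide has reacted, or because iodide 8 is lost by ester-assisted cyclisation. Any enolisation at the wrong terminus would also erode C12′. The fallback sets out from 10 and returns at 21. It changes the order in which the two centres are made, so that the benzylation runs on a simple mono-imide that can be used in excess.
- 10 is coupled to 17 as in step 6 to give tert-butyl 13-[(4R)-4-benzyl-2-oxo-1,3-oxazolidin-3-yl]-13-oxotridecanoate F4.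
- Its sodium enolate (1.5 equiv) is alkylated with 8 to give benzyl 2,4-bis(benzyloxy)-6-{(2S)-2-[(4R)-4-benzyl-2-oxo-1,3-oxazolidine-3-carbonyl]-13-(tert-butoxy)-13-oxotridecyl}benzoate F5.
- Brief treatment with CF3CO2H in CH2Cl2 at 0 °C frees (12S)-12-[(4R)-4-benzyl-2-oxo-1,3-oxazolidine-3-carbonyl]-13-{3,5-bis(benzyloxy)-2-[(benzyloxy)carbonyl]phenyl}tridecanoic acid F6.
- Acylation of 11 as in step 9 gives benzyl 2,4-bis(benzyloxy)-6-{(2S)-2-[(4R)-4-benzyl-2-oxo-1,3-oxazolidine-3-carbonyl]-13-[(4S)-4-benzyl-2-oxo-1,3-oxazolidin-3-yl]-13-oxotridecyl}benzoate F7.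
- Methylation (NaN(SiMe3)2, MeI, −78 °C), which again enolises only the unbranched terminus, gives 21.

**Step 3.** The carboxyl oxygen may displace the neighbouring chloride (lactonisation to the phthalide) once base is present, or the amine catalyst may quaternise at the benzylic chloride. The fallback sets out from 5 and returns at 7. It replaces acyl activation by O-alkylation of the undissociated acid: benzyl 2,2,2-trichloroacetimidate with catalytic CF3SO3H in CH2Cl2/cyclohexane at rt transfers the benzyl group under acidic conditions, where no carboxylate exists. No new compound is made (F0).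

**Step 12.** The C2′ acyl chloride may acylate the activated ring carbon C5 intramolecularly (Friedel–Crafts closure to an indanone), or one terminus may react incompletely or epimerise through a ketene. The fallback sets out from 23 and returns at 25, and avoids any strongly electrophilic acyl species.
- Amide coupling of 23 with N,O-dimethylhydroxylamine hydrochloride (EDC, HOBt, i-Pr2NEt, CH2Cl2) gives benzyl 2,4-bis(benzyloxy)-6-{(2S,12S)-2-[methoxy(methyl)carbamoyl]-13-[methoxy(methyl)amino]-12-methyl-13-oxotridecyl}benzoate F8.
- MeMgBr (THF, 0 °C) then gives 25. The chelated tetrahedral intermediate prevents over-addition, and the hindered benzyl ester is spared at this temperature.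

## Further compounds

F1 | step 13 | 2-[(2S,12S)-2-acetyl-12-methyl-13-oxotetradecyl]-4,6-dihydroxybenzoic acid | CC(=O)[C@@H](CCCCCCCCC[C@H](C)C(C)=O)Cc1cc(O)cc(O)c1C(=O)O
F2 | step 13 | 2,4-diacetoxy-6-[(2S,12S)-2-acetyl-12-methyl-13-oxotetradecyl]benzoic acid | CC(=O)[C@@H](CCCCCCCCC[C@H](C)C(C)=O)Cc1cc(OC(C)=O)cc(OC(C)=O)c1C(=O)O
F3 | step 13 | 2,4-diacetoxy-6-[(2S,12S)-2,12-diacetoxytridecyl]benzoic acid | CC(=O)O[C@@H](CCCCCCCCC[C@H](C)OC(C)=O)Cc1cc(OC(C)=O)cc(OC(C)=O)c1C(=O)O
F4 | step 10 | tert-butyl 13-[(4R)-4-benzyl-2-oxo-1,3-oxazolidin-3-yl]-13-oxotridecanoate | CC(C)(C)OC(=O)CCCCCCCCCCCC(=O)N1[C@H](Cc2ccccc2)COC1=O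
F5 | step 10 | benzyl 2,4-bis(benzyloxy)-6-{(2S)-2-[(4R)-4-benzyl-2-oxo-1,3-oxazolidine-3-carbonyl]-13-(tert-butoxy)-13-oxotridecyl}benzoate | CC(C)(C)OC(=O)CCCCCCCCCC[C@@H](Cc1cc(OCc2ccccc2)cc(OCc2ccccc2)c1C(=O)OCc1ccccc1)C(=O)N1[C@H](Cc2ccccc2)COC1=O
F6 | step 10 | (12S)-12-[(4R)-4-benzyl-2-oxo-1,3-oxazolidine-3-carbonyl]-13-{3,5-bis(benzyloxy)-2-[(benzyloxy)carbonyl]phenyl}tridecanoic acid | OC(=O)CCCCCCCCCC[C@@H](Cc1cc(OCc2ccccc2)cc(OCc2ccccc2)c1C(=O)OCc1ccccc1)C(=O)N1[C@H](Cc2ccccc2)COC1=O
F7 | step 10 | benzyl 2,4-bis(benzyloxy)-6-{(2S)-2-[(4R)-4-benzyl-2-oxo-1,3-oxazolidine-3-carbonyl]-13-[(4S)-4-benzyl-2-oxo-1,3-oxazolidin-3-yl]-13-oxotridecyl}benzoate | O=C(CCCCCCCCCC[C@@H](Cc1cc(OCc2ccccc2)cc(OCc2ccccc2)c1C(=O)OCc1ccccc1)C(=O)N1[C@H](Cc2ccccc2)COC1=O)N1[C@@H](Cc2ccccc2)COC1=O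
F0 | step 3 | none | none
F8 | step 12 | benzyl 2,4-bis(benzyloxy)-6-{(2S,12S)-2-[methoxy(methyl)carbamoyl]-13-[methoxy(methyl)amino]-12-methyl-13-oxotridecyl}benzoate | CON(C)C(=O)[C@@H](CCCCCCCCC[C@H](C)C(=O)N(C)OC)Cc1cc(OCc2ccccc2)cc(OCc2ccccc2)c1C(=O)OCc1ccccc1
A1 | alternative 1 | 6-[(6S,16S)-6,16-bis(tert-butyldimethylsilyloxy)-2,4-dioxoheptadecyl]-2,2-dimethyl-4H-1,3-dioxin-4-one | CC1(C)OC(=O)C=C(CC(=O)CC(=O)C[C@@H](O[Si](C)(C)C(C)(C)C)CCCCCCCCC[C@H](C)O[Si](C)(C)C(C)(C)C)O1
A2 | alternative 1 | benzyl (9S,19S)-9,19-bis(tert-butyldimethylsilyloxy)-3,5,7-trioxoicosanoate | O=C(CC(=O)CC(=O)CC(=O)C[C@@H](O[Si](C)(C)C(C)(C)C)CCCCCCCCC[C@H](C)O[Si](C)(C)C(C)(C)C)OCc1ccccc1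
A3 | alternative 1 | benzyl 2,4-dihydroxy-6-[(2S,12S)-2,12-bis(tert-butyldimethylsilyloxy)tridecyl]benzoate | CC(C)(C)[Si](C)(C)O[C@@H](CCCCCCCCC[C@H](C)O[Si](C)(C)C(C)(C)C)Cc1cc(O)cc(O)c1C(=O)OCc1ccccc1
A4 | alternative 2 | 3,5-bis(benzyloxy)-2-(trimethylsilyl)phenyl trifluoromethanesulfonate | C[Si](C)(C)c1c(OS(=O)(=O)C(F)(F)F)cc(OCc2ccccc2)cc1OCc1ccccc1
A5 | alternative 2 | dibenzyl malonate | O=C(CC(=O)OCc1ccccc1)OCc1ccccc1
A6 | alternative 2 | benzyl 2,4-bis(benzyloxy)-6-(2-benzyloxy-2-oxoethyl)benzoate | O=C(Cc1cc(OCc2ccccc2)cc(OCc2ccccc2)c1C(=O)OCc1ccccc1)OCc1ccccc1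
A7 | alternative 3 | benzyl (5S,15S)-5,15-diacetoxyhexadec-2-ynoate | CC(=O)O[C@@H](CCCCCCCCC[C@H](C)OC(C)=O)CC#CC(=O)OCc1ccccc1
A8 | alternative 3 | 5,5-dimethyl-1,3-bis(trimethylsilyloxy)cyclohexa-1,3-diene | C[Si](C)(C)OC1=CC(O[Si](C)(C)C)=CC(C)(C)C1
A9 | alternative 3 | benzyl 2,4-dihydroxy-6-[(2S,12S)-2,12-diacetoxytridecyl]benzoate | CC(=O)O[C@@H](CCCCCCCCC[C@H](C)OC(C)=O)Cc1cc(O)cc(O)c1C(=O)OCc1ccccc1
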